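The ratio of target to starting material climbs within hours in the dawn run and then fades, from 0.202 at 2.08 d to 0.0935 at 8.00 d.

| setting | dawn | summer | flask |
|---|---|---|---|
| starting material | 10 mM | 6.7 mM | 10 mM |
| coupling partner | 12 mM | 12 mM | 12.0 mM |
| second substrate | 50 mM | 50 mM | 50.0 mM |
| remark | the very flask that is asked about, followed so far | run made earlier |  |
| time |  |  | 15 d |

| run | time / d | target / % | starting material / % |
|---|---|---|---|
| dawn | 0.167 | 13.9 | 86.6 |
| dawn | 0.625 | 18.9 | 81.7 |
| dawn | 2.08 | 16.7 | 82.8 |
| dawn | 8.00 | 8.3 | 88.8 |
| summer | 0.167 | 13.2 | 86.5 |
| summer | 0.625 | 19.9 | 80.5 |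
| summer | 2.50 | 16.9 | 82.8 |
| summer | 10.0 | 6.3 | 90.7 |

(readings scatter by 0.5 percentage points)

- the earlier runs were read with a standard deviation of 0.5 percentage points

- time up to 15 d at which target stands highest
- the amount of target, in percent of the starting material charged, at that time

On the fastest rung, target rises towards a ceiling. With the highest dawn reading, 18.9 %, as that ceiling, the first reading gives an approach rate (relaxation rate) of 7.96 d⁻¹.

On the slow rung, the ratio loses 0.130 d⁻¹. This is the fade rate, the first-order fall of target over starting material per day. The summer run gives 0.144 d⁻¹.

Approach is much faster than fade, so the peak stands where the rising curve meets the sinking ceiling, at ln(approach/fade)/(approach − fade), which is 0.525 d. Going round once more, the ceiling at the start lies higher, at 20.2 %. The approach rate then drops to 6.95 d⁻¹, and the peak moves to 0.583 d, with a height near the reading of 18.9 %.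

The forecast gives 0.7 d and 19.2 %, later than this reckoning, holding that “The target peaks where the rising curve meets this sinking ceiling”.

The flask gives 18.6 % at 0.629 d.

    starting material + coupling partner ⇌ target (K = 35.0 M⁻¹, k = 0.00182 M⁻¹ s⁻¹)
    second substrate + coupling partner ⇌ second product (K = 8.30 M⁻¹, k = 0.00340 M⁻¹ s⁻¹)
    coupling partner → decomposed reagent (k = 2.18 × 10⁻⁶ s⁻¹)
    coupling partner + target → over-reaction product (k = 5.03 × 10⁻⁵ M⁻¹ s⁻¹)

A run of this flask without the reverse step, target to starting material and coupling partner, reaches a best of 85.6 % against 18.6 %, the largest single effect on that height among the steps and levels tried. The fade rate carries the flask's ratio at the best time, 0.230, down to 0.0355 at 15.0 d, where the flask stands at 0.0439. In the neighbour flask with 200 mM of second substrate, the best of 11.9 %, with the rest of the charge taken as starting material, fades over the whole 15 d to 0.0193, but that neighbour flask stands at 0.0528 and still holds 2.45 mM of second product against 0.506 mM.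

All runs were computed with made-up constants.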